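Taiwanhomoflavone A is a 3′–8″-linked biflavone. Both pyranone rings C repeat one motif: O1 on ring A, C2 bearing an aryl group, C3, and C4=O back on ring A. Everything rests on cutting C2–C3 in both halves at once. Each future C2 is parked as an aroyl ester on the phenol oxygen that will become O1, ortho to the acetyl group that supplies C3 and C4. Excess lithium amide then shifts both aroyl groups from oxygen to carbon in one operation. The precursor is a biaryl bis(2-acyloxyacetophenone): the ring B acid esterified to the methylated ring A, and a 4-benzyloxybenzoate on the crowded phenol beside the biaryl bond.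

Key step: step 8

Assumption: the SMILES carries no stereodescriptor, so the 3′–8″ biaryl axis is taken as configurationally undefined. The target has no stereocentre and no step has to control one.

Step 1
Reactants: 1 2,4,6-trihydroxyacetophenone
Product: 2 1-[2,4-bis(benzyloxy)-6-hydroxyphenyl]ethan-1-one
Conditions: BnBr (2.1 equiv), K2CO3 (2.2 equiv), DMF, 60 °C
Reagents that add atoms: benzyl bromide, BrCc1ccccc1
Why: Williamson ether synthesis; once the 4-OH and one ortho OH have reacted, the last hydroxyl is locked in a hydrogen bond to the ketone and is too poor a nucleophile under carbonate conditions, so alkylation should stop at the diether.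

Step 2
Reactants: 2 1-[2,4-bis(benzyloxy)-6-hydroxyphenyl]ethan-1-one
Product: 3 1-[4,6-bis(benzyloxy)-2-hydroxy-3-iodophenyl]ethan-1-one
Conditions: NIS (1.05 equiv), TFA (10 mol %), MeCN, 0 °C to rt
Reagents that add atoms: N-iodosuccinimide, O=C1CCC(=O)N1I
Why: Electrophilic aromatic iodination; both free ring positions are activated by three oxygens, but C3 lies between the small OH and one OBn while C5 is walled in by two OBn groups, so iodine should enter ortho to the free phenol, as is established for 4,6-dialkoxy-2-hydroxyacetophenones.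

Step 3
Reactants: 3 1-[4,6-bis(benzyloxy)-2-hydroxy-3-iodophenyl]ethan-1-one; 4 [2-methoxy-5-(methoxycarbonyl)phenyl]boronic acid
Product: 6 3-[3-acetyl-4,6-bis(benzyloxy)-2-hydroxyphenyl]-4-methoxybenzoic acid, via biaryl methyl ester 5 (not isolated)
Conditions: Pd(OAc)2 (5 mol %), SPhos (10 mol %), K3PO4 (3 equiv), dioxane/H2O, 90 °C; then LiOH·H2O (5 equiv), 50 °C, same flask; 1 M HCl
Reagents that add atoms: lithium hydroxide, [Li+].[OH-] (oxygen of the new acid OH)
Why: Suzuki-Miyaura coupling followed by ester saponification; the bulky, electron-rich biarylphosphine is suited to tri-ortho-substituted biaryls, aryl iodides add to zerovalent palladium even as phenoxides, and ketone, phenol and benzyl ethers are inert to aqueous LiOH.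

Step 4
Reactants: 7 2,6-dimethoxytoluene
Product: 9 3,5-dimethoxy-4-methylphenol, via aryl pinacol boronate 8 (not isolated)
Conditions: [Ir(OMe)(cod)]2 (1.5 mol %), dtbpy (3 mol %), B2pin2 (0.6 equiv), THF, 80 °C; then 30% H2O2, aq NaOH, 0 °C to rt, same flask; 1 M HCl
Reagents that add atoms: bis(pinacolato)diboron, CC1(C)OB(OC1(C)C)B1OC(C)(C)C(C)(C)O1 (boryl group of 8); hydrogen peroxide, OO (phenol oxygen of 9)
Why: Sterically governed iridium-catalysed C-H borylation and boronate oxidation; the oxygen must sit meta to both methoxy groups, where electrophilic substitution cannot reach, and C4-H is the only ring C-H without an ortho substituent, so this 1,2,3-trisubstituted arene should be borylated there.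

Step 5
Reactants: 9 3,5-dimethoxy-4-methylphenol
Product: 10 1-(6-hydroxy-2,4-dimethoxy-3-methylphenyl)ethan-1-one
Conditions: BF3·OEt2 (3 equiv), AcOH, 85 °C; H2O work-up
Reagents that add atoms: acetic acid, CC(=O)O
Why: Friedel-Crafts/Fries-type ortho-acylation of a phenol, routine for 3,4,5-trisubstituted phenols; 9 is symmetric and its para position is blocked by methyl, so only one C-acyl product is possible, and the boron difluoride chelate of the product holds back a second acylation.

Step 6
Reactants: 6 3-[3-acetyl-4,6-bis(benzyloxy)-2-hydroxyphenyl]-4-methoxybenzoic acid; 10 1-(6-hydroxy-2,4-dimethoxy-3-methylphenyl)ethan-1-one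
Product: 11 2-acetyl-3,5-dimethoxy-4-methylphenyl 3-[3-acetyl-4,6-bis(benzyloxy)-2-hydroxyphenyl]-4-methoxybenzoate
Conditions: 10 (1.3 equiv), EDC·HCl (1.3 equiv), DMAP (0.3 equiv), CH2Cl2, 0 °C to rt
Reagents that add atoms: none
Why: Steglich esterification; the phenol of 10 has one open ortho side, whereas the phenol inside 6 is chelated to its acetyl group, shut in by the biaryl ring and unable to reach its own carboxyl group, so the activated acid should be taken by 10 and not by a second molecule of 6.

Step 7
Reactants: 11 2-acetyl-3,5-dimethoxy-4-methylphenyl 3-[3-acetyl-4,6-bis(benzyloxy)-2-hydroxyphenyl]-4-methoxybenzoate; 12 4-(benzyloxy)benzoic acid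
Product: 14 2-acetyl-3,5-dimethoxy-4-methylphenyl 3-{3-acetyl-4,6-bis(benzyloxy)-2-[4-(benzyloxy)benzoyloxy]phenyl}-4-methoxybenzoate, via 4-(benzyloxy)benzoyl chloride 13 (not isolated)
Conditions: 12 (2 equiv), (COCl)2, DMF (cat.), CH2Cl2, rt, evaporate; then 11, Et3N (4 equiv), DMAP (0.5 equiv), CH2Cl2, 0 °C to 40 °C
Reagents that add atoms: oxalyl chloride, O=C(Cl)C(=O)Cl (chlorine of 13)
Why: Acid chloride formation and DMAP-catalysed O-acylation; the N-acylpyridinium ion acylates even di-ortho-substituted, chelated phenols, and an amine base is too weak to enolise the ketones, so the ester already present should stay where it is.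

Step 8
Reactants: 14 2-acetyl-3,5-dimethoxy-4-methylphenyl 3-{3-acetyl-4,6-bis(benzyloxy)-2-[4-(benzyloxy)benzoyloxy]phenyl}-4-methoxybenzoate
Product: 15 1-[4-(benzyloxy)phenyl]-3-{4,6-bis(benzyloxy)-2-hydroxy-3-[5-(3-(6-hydroxy-2,4-dimethoxy-3-methylphenyl)-3-oxopropanoyl)-2-methoxyphenyl]phenyl}propane-1,3-dione
Conditions: LiN(SiMe3)2 (6 equiv), THF (0.02 M), −78 °C to −10 °C; 1 M HCl
Reagents that add atoms: none
Why: LiN(SiMe3)2 deprotonates both acetyl groups, and each lithium enolate adds to the ester carbonyl on the neighbouring ring oxygen through a transient six-membered alkoxide (6-enolendo-exo-trig), which collapses to a lithium phenoxide and a 1,3-diketone that further base traps as its enolate, so at least four equivalents are consumed and the sequence is pulled forward. This is the Baker-Venkataraman rearrangement, run at two sites of one molecule as is known for bis(2-acyloxyacetophenones). No ring persists and no stereocentre forms; the two new bonds are C2-C3 of half 1 and C2-C3 of half 2. The selectivity needed is that each aroyl group reaches its own enolate carbon, and the ortho placement of ester and acetyl on each ring A secures it, because the other enolate could be reached only through a strained macrocyclic or an intermolecular Claisen path that cold, dilute conditions disfavour. The non-nucleophilic amide base avoids ester cleavage, and migration relieves the crowding of the benzoate wedged between the acetyl group and the biaryl bond.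

Step 9
Reactants: 15 bis(1,3-diketone) of step 8
Product: 16 2-{3-[5,7-bis(benzyloxy)-2-(4-(benzyloxy)phenyl)-4-oxo-4H-chromen-8-yl]-4-methoxyphenyl}-5,7-dimethoxy-6-methyl-4H-chromen-4-one
Conditions: NaOAc (anhydrous, 6 equiv), AcOH, 110 °C
Reagents that add atoms: none
Why: Cyclodehydration of 2-hydroxyaryl 1,3-diketones to flavones (each phenol adds 6-exo-trig to the aryl ketone carbonyl and the hemiketal loses water); each diketone has only one free ortho phenol because the other ortho oxygen is still OMe or OBn, which fixes the 6-methyl and 8-aryl patterns, and the acetate buffer spares benzyl ethers that a mineral acid could cleave or shift to carbon.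

Step 10
Reactants: 16 protected biflavone of step 9
Product: 17 Taiwanhomoflavone A
Conditions: BCl3 (1 M in CH2Cl2, 12 equiv), C6HMe5 (10 equiv), CH2Cl2, −78 °C to 0 °C; H2O
Reagents that add atoms: none
Why: Lewis acid ether cleavage; BCl3 with pentamethylbenzene as a non-basic benzyl cation trap removes aryl benzyl ethers without C-benzylation of the phloroglucinol ring, and it cleaves only the methyl ether (5-OMe) that can chelate boron together with the C4 carbonyl, so 7-OMe and 4′-OMe should stay and no Wessely-Moser ring opening is expected at this temperature.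

Compound list
1 | 2,4,6-trihydroxyacetophenone | CC(=O)c1c(O)cc(O)cc1O | starting material
2 | 1-[2,4-bis(benzyloxy)-6-hydroxyphenyl]ethan-1-one | CC(=O)c1c(O)cc(OCc2ccccc2)cc1OCc1ccccc1 | intermediate
3 | 1-[4,6-bis(benzyloxy)-2-hydroxy-3-iodophenyl]ethan-1-one | CC(=O)c1c(O)c(I)c(OCc2ccccc2)cc1OCc1ccccc1 | intermediate
4 | [2-methoxy-5-(methoxycarbonyl)phenyl]boronic acid | COC(=O)c1ccc(OC)c(B(O)O)c1 | starting material
5 | methyl 3-[3-acetyl-4,6-bis(benzyloxy)-2-hydroxyphenyl]-4-methoxybenzoate | COC(=O)c1ccc(OC)c(-c2c(O)c(C(C)=O)c(OCc3ccccc3)cc2OCc2ccccc2)c1 | intermediate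
6 | 3-[3-acetyl-4,6-bis(benzyloxy)-2-hydroxyphenyl]-4-methoxybenzoic acid | OC(=O)c1ccc(OC)c(-c2c(O)c(C(C)=O)c(OCc3ccccc3)cc2OCc2ccccc2)c1 | intermediate
7 | 2,6-dimethoxytoluene | Cc1c(OC)cccc1OC | starting material
8 | 2-(3,5-dimethoxy-4-methylphenyl)-4,4,5,5-tetramethyl-1,3,2-dioxaborolane | COc1cc(B2OC(C)(C)C(C)(C)O2)cc(OC)c1C | intermediate
9 | 3,5-dimethoxy-4-methylphenol | COc1cc(O)cc(OC)c1C | intermediate
10 | 1-(6-hydroxy-2,4-dimethoxy-3-methylphenyl)ethan-1-one | CC(=O)c1c(O)cc(OC)c(C)c1OC | intermediate
11 | 2-acetyl-3,5-dimethoxy-4-methylphenyl 3-[3-acetyl-4,6-bis(benzyloxy)-2-hydroxyphenyl]-4-methoxybenzoate | CC(=O)c1c(OC(=O)c2ccc(OC)c(-c3c(O)c(C(C)=O)c(OCc4ccccc4)cc3OCc3ccccc3)c2)cc(OC)c(C)c1OC | intermediate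
12 | 4-(benzyloxy)benzoic acid | O=C(O)c1ccc(OCc2ccccc2)cc1 | starting material
13 | 4-(benzyloxy)benzoyl chloride | O=C(Cl)c1ccc(OCc2ccccc2)cc1 | intermediate
14 | diester, 2-acetyl-3,5-dimethoxy-4-methylphenyl 3-{3-acetyl-4,6-bis(benzyloxy)-2-[4-(benzyloxy)benzoyloxy]phenyl}-4-methoxybenzoate | CC(=O)c1c(OC(=O)c2ccc(OC)c(-c3c(OC(=O)c4ccc(OCc5ccccc5)cc4)c(C(C)=O)c(OCc4ccccc4)cc3OCc3ccccc3)c2)cc(OC)c(C)c1OC | intermediate
15 | bis(1,3-diketone) with both ortho phenols free | COc1cc(O)c(C(=O)CC(=O)c2ccc(OC)c(-c3c(O)c(C(=O)CC(=O)c4ccc(OCc5ccccc5)cc4)c(OCc4ccccc4)cc3OCc3ccccc3)c2)c(OC)c1C | intermediate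
16 | 5-O-methyl-5″,7″,4‴-tri-O-benzyl taiwanhomoflavone A | COc1ccc(-c2cc(=O)c3c(OC)c(C)c(OC)cc3o2)cc1-c1c(OCc2ccccc2)cc(OCc2ccccc2)c2c(=O)cc(-c3ccc(OCc4ccccc4)cc3)oc12 | intermediate
17 | Taiwanhomoflavone A | COc1ccc(-c2cc(=O)c3c(O)c(C)c(OC)cc3o2)cc1-c1c(O)cc(O)c2c(=O)cc(-c3ccc(O)cc3)oc12 | target

Total step count: 10.
Longest linear sequence: 8 (steps 1, 2, 3, 6, 7, 8, 9, 10). Steps 4 and 5 form the side branch to 10.

Steps most likely to fail

1. Step 8.
- **Risk:** the two migrations may run at different rates, with the crowded benzoate of half 2 lagging. The long exposure to base needed for the slower site could then erode the faster one by ester cleavage or retro-Claisen fragmentation.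
- **Fallback (sets out from 11, returns at 16):** the two acyl transfers are uncoupled and the pyranones are built one after the other.
  - Compound 11 carries only the ring B ester. LiN(SiMe3)2 (5 equiv) in THF moves that single aroyl group and should give the half 1 diketone F1.
  - NaOAc in hot AcOH closes it to the flavone hydroxyketone F2.
  - The remaining hindered phenol is aroylated with 13 (Et3N, DMAP) to the flavone benzoate F3.
  - A single Baker-Venkataraman transfer gives the flavone diketone F4, and the same cyclodehydration delivers 16.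

2. Step 3.
- **Risk:** oxidative addition to the electron-rich iodophenoxide may be slow enough for protodeboronation of the ortho-methoxy boronic acid and reductive loss of iodine to take over.
- **Fallback (sets out from 3, returns at 11):** the phenol is masked before the coupling.
  - MOMCl and iPr2NEt convert 3 into the MOM-protected iodide F5, a neutral and more electrophilic partner.
  - The coupling with 4 gives the MOM-protected biaryl ester F6, and LiOH gives the MOM-protected biaryl acid F7.
  - Steglich esterification with 10, now without any competing phenol, gives the MOM-protected monoester F8.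
  - Brief TFA in CH2Cl2 at 0 °C removes the acetal, which is labile next to the ketone, and returns 11.

3. Step 10.
- **Risk:** the warming needed to clear the 5-O-methyl group may begin to erode 7-OMe or 4′-OMe. Debenzylation may also stall on poorly soluble boron phenoxides, or benzyl cations may escape the trap and alkylate C6″.
- **Fallback (sets out from 16, returns at 17):** the two kinds of ether are removed by unrelated chemistry.
  - Hydrogenolysis (H2, 10% Pd/C, THF/MeOH) strips the three benzyl ethers without forming cations and gives the 5-O-methyl ether of the target F9.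
  - AlCl3 in MeCN at 60 °C then cleaves only the methoxy group peri to the C4 carbonyl through its aluminium chelate, giving 17.

Further compounds
F1 | step 8 | half 1 diketone (ring B aroyl group transferred, half 2 still a hydroxyacetophenone) | COc1cc(O)c(C(=O)CC(=O)c2ccc(OC)c(-c3c(O)c(C(C)=O)c(OCc4ccccc4)cc3OCc3ccccc3)c2)c(OC)c1C
F2 | step 8 | flavone hydroxyketone, 2-[3-(3-acetyl-4,6-bis(benzyloxy)-2-hydroxyphenyl)-4-methoxyphenyl]-5,7-dimethoxy-6-methyl-4H-chromen-4-one | COc1ccc(-c2cc(=O)c3c(OC)c(C)c(OC)cc3o2)cc1-c1c(O)c(C(C)=O)c(OCc2ccccc2)cc1OCc1ccccc1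
F3 | step 8 | flavone benzoate (4-(benzyloxy)benzoate of F2) | COc1ccc(-c2cc(=O)c3c(OC)c(C)c(OC)cc3o2)cc1-c1c(OC(=O)c2ccc(OCc3ccccc3)cc2)c(C(C)=O)c(OCc2ccccc2)cc1OCc1ccccc1
F4 | step 8 | flavone diketone (half 2 aroyl group transferred) | COc1ccc(-c2cc(=O)c3c(OC)c(C)c(OC)cc3o2)cc1-c1c(O)c(C(=O)CC(=O)c2ccc(OCc3ccccc3)cc2)c(OCc2ccccc2)cc1OCc1ccccc1
F5 | step 3 | MOM-protected iodide, 1-[4,6-bis(benzyloxy)-3-iodo-2-(methoxymethoxy)phenyl]ethan-1-one | CC(=O)c1c(OCOC)c(I)c(OCc2ccccc2)cc1OCc1ccccc1
F6 | step 3 | MOM-protected biaryl ester | COC(=O)c1ccc(OC)c(-c2c(OCOC)c(C(C)=O)c(OCc3ccccc3)cc2OCc2ccccc2)c1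
F7 | step 3 | MOM-protected biaryl acid | OC(=O)c1ccc(OC)c(-c2c(OCOC)c(C(C)=O)c(OCc3ccccc3)cc2OCc2ccccc2)c1
F8 | step 3 | MOM-protected monoester | CC(=O)c1c(OC(=O)c2ccc(OC)c(-c3c(OCOC)c(C(C)=O)c(OCc4ccccc4)cc3OCc3ccccc3)c2)cc(OC)c(C)c1OC
F9 | step 10 | 5-O-methyl ether of the target | COc1ccc(-c2cc(=O)c3c(OC)c(C)c(OC)cc3o2)cc1-c1c(O)cc(O)c2c(=O)cc(-c3ccc(O)cc3)oc12
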